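**Plan**

- Retrosynthesis: the two helpers (O6‑benzyl, C4‑phenylthio) are removed first. The pyran bonds C4–C4a and C3–C2 are then cut together, as a formal [4+2] of an aryl oxocarbenium ion with an ethylene equivalent. Next comes O1–C2 (aryl enol ether from a C43 methyl ketone and a hydroquinone monoether), and last the C2=C3 alkene of solanesol (loss of C1 and C2).
- Enabling feature: O1 joins the aromatic carbon C8a to C2. C‑protonation of the enol ether therefore turns C4a=C8a–O1(+)=C2 into a cationic 2‑oxonia‑diene. C8 carries a methyl group, so only C4a can close the ring.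
- Forward: solanesol supplies the whole side chain, C2 and its methyl group, with all (E)‑alkenes in place. The aromatic ring is bought as 2,3‑dimethylhydroquinone. The dihydropyran ring is the only ring made, in the key step.
- Stereochemistry: the single stereocenter C2 (R) is set in the key step by a confined chiral Brønsted acid (ion‑pair control). The seven stereogenic (E)‑alkenes come from solanesol and are never touched.

Key step: step 6

Assumption: the sense of induction of the chiral acid in the new step cannot be predicted; the enantiomer that favours the 2R series is fixed in a first screen, and the route is written for it.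

Remark: "C41 chain" means (3E,7E,11E,15E,19E,23E,27E)‑4,8,12,16,20,24,28,32‑octamethyltritriaconta‑3,7,11,15,19,23,27,31‑octaen‑1‑yl. Compounds 2 and 3 are racemic, and one enantiomer is drawn.

**Step 1**
Reactants: 1 solanesol
Product: 2 rac‑2,3‑epoxysolanesol (trans epoxide)
Conditions: VO(acac)2 (2 mol %), t‑BuOOH (1.2 equiv), CH2Cl2, 0 °C to rt
Reagents that add atoms: tert‑butyl hydroperoxide CC(C)(C)OO
Why: Hydroxyl‑directed vanadium‑catalysed epoxidation should oxidise only the allylic alcohol alkene and leave the eight isolated trisubstituted alkenes alone; the two new stereocenters are racemic and are destroyed in step 2.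

**Step 2**
Reactants: 2 rac‑2,3‑epoxysolanesol
Product: 4 octaprenylacetone, (5E,9E,13E,17E,21E,25E,29E)‑6,10,14,18,22,26,30,34‑octamethylpentatriaconta‑5,9,13,17,21,25,29,33‑octaen‑2‑one, via triol 3 (not isolated)
Conditions: H5IO6 (2.2 equiv), THF/H2O, 0 °C to rt
Reagents that add atoms: water O
Why: Aqueous periodic acid should open the epoxy alcohol to the 1,2,3‑triol and cleave both glycol bonds (Malaprade cleavage), which leaves the methyl ketone and removes C1 and C2 of solanesol as formaldehyde and formic acid; no six‑membered cation‑olefin closure is available from the tertiary epoxide carbon.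

**Step 3**
Reactants: 4 octaprenylacetone
Product: 6 kinetic enol triflate of 4, (5E,9E,13E,17E,21E,25E,29E)‑6,10,14,18,22,26,30,34‑octamethylpentatriaconta‑1,5,9,13,17,21,25,29,33‑nonaen‑2‑yl trifluoromethanesulfonate, via lithium enolate 5 (not isolated)
Conditions: LDA (1.1 equiv), THF, −78 °C; then PhNTf2, −78 to 0 °C
Reagents that add atoms: N‑phenylbis(trifluoromethanesulfonimide) O=S(=O)(N(c1ccccc1)S(=O)(=O)C(F)(F)F)C(F)(F)F
Why: Kinetic deprotonation of the methyl ketone at the methyl group and O‑sulfonylation of the lithium enolate (enol triflate formation) should give the terminal enol triflate; any internal regioisomer would lead to the same oxocarbenium ion in step 6.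

**Step 4**
Reactants: 7 2,3‑dimethylhydroquinone
Product: 8 4‑(benzyloxy)‑2,3‑dimethylphenol
Conditions: BnBr (0.9 equiv), K2CO3, acetone, reflux, argon
Reagents that add atoms: benzyl bromide BrCc1ccccc1
Why: Williamson monoalkylation of the symmetric hydroquinone, whose two hydroxyl groups are equivalent, can give only one monoether, to be separated from diether and recovered 7.

**Step 5**
Reactants: 6 kinetic enol triflate of 4; 8 4‑(benzyloxy)‑2,3‑dimethylphenol
Product: 9 aryl enol ether, 1‑(benzyloxy)‑2,3‑dimethyl‑4‑{[(5E,9E,13E,17E,21E,25E,29E)‑6,10,14,18,22,26,30,34‑octamethylpentatriaconta‑1,5,9,13,17,21,25,29,33‑nonaen‑2‑yl]oxy}benzene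
Conditions: Pd2(dba)3 (2.5 mol %), 2‑(di‑tert‑butylphosphino)biphenyl (6 mol %), NaOtBu (1.2 equiv), toluene, 80 °C
Reagents that add atoms: none
Why: Buchwald‑Hartwig‑type C–O cross‑coupling (oxidative addition of the enol triflate to zerovalent palladium, phenoxide exchange, reductive elimination) should give the 1,1‑disubstituted aryl enol ether, with the chain alkenes and the benzyl ether inert.

**Step 6**
Reactants: 9 aryl enol ether; 10 phenyl vinyl sulfide
Product: 12 (2R)‑6‑(benzyloxy)‑2,7,8‑trimethyl‑4‑(phenylsulfanyl)‑2‑(C41 chain)chromane (both C4 epimers), via oxocarbenium ion 11 (not isolated)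
Conditions: 10 (8 equiv), chiral IDPi acid [imidodiphosphorimidate of two like‑configured 3,3'‑bis(3,5‑bis(trifluoromethyl)phenyl)‑1,1'‑bi‑2‑naphthol units, both P=N nitrogens carrying SO2CF3] (5 mol %, the enantiomer that gives the 2R chromane), 5 Å molecular sieves, toluene/CH2Cl2, −60 to −30 °C
Reagents that add atoms: none
Why: Proposed new method: C‑protonation of the 1,1‑disubstituted enol ether 9 by the confined chiral acid gives the contact ion pair of aryl oxocarbenium ion 11, a cationic 2‑oxonia‑diene (C4a=C8a–O1(+)=C2), which undergoes an asynchronous inverse‑electron‑demand [4+2] cycloaddition with the small, weakly basic dienophile 10: C3 bonds to C2, the developing thionium carbon C4 collapses onto aromatic C4a, and proton loss rearomatises the ring and returns the acid. The closest known reaction types are the Lewis acid promoted oxa‑Povarov reaction of aryl oxocarbenium ions with alkenes (racemic) and confined chiral acid catalysed additions to oxocarbenium ions made by protonating enol ethers (asymmetric spiroacetalisation). The dihydropyran ring closes as a formal [4+2] cycloaddition; if the process is stepwise, its second bond forms by 6‑exo‑trig Friedel‑Crafts attack of C4a on the thionium carbon. The C2 stereocenter is controlled by the catalyst anion: protonation of the s‑cis enol ether places the methyl group inside and the chain outside the diene, and the anion pocket shields one diene face so that 10 adds to the face that gives 2R; the C4 configuration does not matter because the sulfur leaves in step 7. The step needs chemoselectivity for 10 over the eight trisubstituted chain alkenes and over unreacted 9, which the steric demand of a cycloaddition that bonds both alkene carbons should secure for the monosubstituted 10 used in excess. It also needs regioselective closure, secured because C4a is the only free position ortho to O1 (C8 bears a methyl group) and is activated by O1 and by the para methyl group on C7.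

**Step 7**
Reactants: 12 (2R)‑4‑(phenylsulfanyl)chromane benzyl ether
Product: 14 plastochromanol 8, via dilithio species 13 (not isolated)
Conditions: lithium 4,4'‑di‑tert‑butylbiphenylide (6 equiv), THF, −78 to −40 °C; then MeOH
Reagents that add atoms: none
Why: Reductive lithiation by the arene radical anion (dissolving‑metal type cleavage) should break the benzylic C4–S bond and the benzyl–oxygen bond, and protonation of the C4 carbanion and the phenoxide gives the CH2 group and the free phenol; the isolated alkenes, the aryl alkyl ether and C2, to which no bond is broken, should be untouched.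

**Compound list**

1 | solanesol, (2E,6E,10E,14E,18E,22E,26E,30E)‑3,7,11,15,19,23,27,31,35‑nonamethylhexatriaconta‑2,6,10,14,18,22,26,30,34‑nonaen‑1‑ol | CC(C)=CCC/C(C)=C/CC/C(C)=C/CC/C(C)=C/CC/C(C)=C/CC/C(C)=C/CC/C(C)=C/CC/C(C)=C/CC/C(C)=C/CO | starting material

2 | rac‑2,3‑epoxysolanesol, [(2R*,3R*)‑3‑methyl‑3‑(C41 chain)oxiran‑2‑yl]methanol | CC(C)=CCC/C(C)=C/CC/C(C)=C/CC/C(C)=C/CC/C(C)=C/CC/C(C)=C/CC/C(C)=C/CC/C(C)=C/CC[C@@]1(C)O[C@@H]1CO | intermediate

3 | triol, (2R*,3S*)‑2,3‑dihydroxy‑2,3‑dihydrosolanesol | CC(C)=CCC/C(C)=C/CC/C(C)=C/CC/C(C)=C/CC/C(C)=C/CC/C(C)=C/CC/C(C)=C/CC/C(C)=C/CC[C@](C)(O)[C@H](O)CO | intermediate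

4 | octaprenylacetone, (5E,9E,13E,17E,21E,25E,29E)‑6,10,14,18,22,26,30,34‑octamethylpentatriaconta‑5,9,13,17,21,25,29,33‑octaen‑2‑one | CC(C)=CCC/C(C)=C/CC/C(C)=C/CC/C(C)=C/CC/C(C)=C/CC/C(C)=C/CC/C(C)=C/CC/C(C)=C/CCC(C)=O | intermediate

5 | lithium enolate of 4 (1‑en‑2‑olate) | CC(C)=CCC/C(C)=C/CC/C(C)=C/CC/C(C)=C/CC/C(C)=C/CC/C(C)=C/CC/C(C)=C/CC/C(C)=C/CCC(=C)O[Li] | intermediate

6 | kinetic enol triflate of 4 | CC(C)=CCC/C(C)=C/CC/C(C)=C/CC/C(C)=C/CC/C(C)=C/CC/C(C)=C/CC/C(C)=C/CC/C(C)=C/CCC(=C)OS(=O)(=O)C(F)(F)F | intermediate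

7 | 2,3‑dimethylhydroquinone (2,3‑dimethylbenzene‑1,4‑diol) | Cc1c(O)ccc(O)c1C | starting material

8 | 4‑(benzyloxy)‑2,3‑dimethylphenol | Cc1c(O)ccc(OCc2ccccc2)c1C | intermediate

9 | aryl enol ether of 4 and 8 | CC(C)=CCC/C(C)=C/CC/C(C)=C/CC/C(C)=C/CC/C(C)=C/CC/C(C)=C/CC/C(C)=C/CC/C(C)=C/CCC(=C)Oc1ccc(OCc2ccccc2)c(C)c1C | intermediate

10 | phenyl vinyl sulfide | C=CSc1ccccc1 | starting material

11 | aryl oxocarbenium ion of 9 (ion pair with the catalyst anion) | CC(C)=CCC/C(C)=C/CC/C(C)=C/CC/C(C)=C/CC/C(C)=C/CC/C(C)=C/CC/C(C)=C/CC/C(C)=C/CCC(C)=[O+]c1ccc(OCc2ccccc2)c(C)c1C | intermediate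

12 | (2R)‑6‑(benzyloxy)‑2,7,8‑trimethyl‑4‑(phenylsulfanyl)‑2‑(C41 chain)chromane, both C4 epimers | CC(C)=CCC/C(C)=C/CC/C(C)=C/CC/C(C)=C/CC/C(C)=C/CC/C(C)=C/CC/C(C)=C/CC/C(C)=C/CC[C@]1(C)CC(Sc3ccccc3)c2cc(OCc3ccccc3)c(C)c(C)c2O1 | intermediate

13 | (2R)‑4‑lithio‑2,7,8‑trimethyl‑2‑(C41 chain)chroman‑6‑olate, lithium salt | CC(C)=CCC/C(C)=C/CC/C(C)=C/CC/C(C)=C/CC/C(C)=C/CC/C(C)=C/CC/C(C)=C/CC/C(C)=C/CC[C@]1(C)CC([Li])c2cc(O[Li])c(C)c(C)c2O1 | intermediate

14 | plastochromanol 8, (2R)‑2,7,8‑trimethyl‑2‑(C41 chain)chroman‑6‑ol | CC(C)=CCC/C(C)=C/CC/C(C)=C/CC/C(C)=C/CC/C(C)=C/CC/C(C)=C/CC/C(C)=C/CC/C(C)=C/CC[C@]1(C)CCc2cc(O)c(C)c(C)c2O1 | target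

**Totals**

Total step count: 7. Longest linear sequence: 6 steps (steps 1, 2, 3, 5, 6 and 7, from solanesol 1).

**Steps most likely to fail**

Step 6 (new method). Three processes may defeat it. The catalyst anion may discriminate poorly between the two faces of the oxocarbenium ion, which would give low enantioselectivity. The C4 thionium centre may be captured by the nearest chain alkene (cation‑olefin cyclisation) instead of by C4a. The oxocarbenium ion may also be consumed by the enol ether itself. The fallback uses known chemistry, sets out from ketone 4 and returns at 14.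
- A catalytic asymmetric Corey‑Chaykovsky epoxidation of 4 would give (R)‑2‑methyl‑2‑(C41 chain)oxirane F1, whose methylide carbon is the future C3. It would use dimethyloxosulfonium methylide from Me3S(O)I and NaH, LaLi3(binaphthoxide)3 with tris(2,4,6‑trimethoxyphenyl)phosphine oxide, THF, rt, with the catalyst antipode chosen for the R series.
- Blanc chloromethylation of commercial 1,4‑dimethoxy‑2,3‑dimethylbenzene (paraformaldehyde, HCl) would give 1‑(chloromethyl)‑2,5‑dimethoxy‑3,4‑dimethylbenzene F2, and magnesium in THF its Grignard reagent, (2,5‑dimethoxy‑3,4‑dimethylbenzyl)magnesium chloride F3.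
- CuI‑catalysed opening of F1 at its CH2 carbon by F3 would give (R)‑4‑(2,5‑dimethoxy‑3,4‑dimethylphenyl)‑2‑(C41 chain)butan‑2‑ol F4 without touching the stereocenter.
- Oxidative demethylation with (NH4)2Ce(NO3)6 in aqueous acetonitrile at 0 °C would give (R)‑2‑[3‑hydroxy‑3‑(C41 chain)butyl]‑5,6‑dimethyl‑1,4‑benzoquinone F5.
- HC(OMe)3 and MeOH with a trace of acid would close the tertiary hydroxyl group onto the C8a carbonyl to give the cyclic methyl ketal (2R)‑8a‑methoxy‑2,7,8‑trimethyl‑2‑(C41 chain)‑2,3,4,8a‑tetrahydro‑6H‑chromen‑6‑one F6.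
- Reduction of F6 with ascorbic acid would aromatise it to 14 with retention at C2, because the C2–O bond is never broken.

Step 5. Base‑induced loss of the triflate (elimination, or sulfonyl transfer to the hindered phenoxide) may outrun C–O reductive elimination. The fallback sets out from 6 and returns at 9. Miyaura borylation (B2pin2, PdCl2(PPh3)2, PPh3, KOPh, toluene, 50 °C) would give the alkenyl pinacol boronate 2‑[(5E,9E,13E,17E,21E,25E,29E)‑6,10,14,18,22,26,30,34‑octamethylpentatriaconta‑1,5,9,13,17,21,25,29,33‑nonaen‑2‑yl]‑4,4,5,5‑tetramethyl‑1,3,2‑dioxaborolane F7. Chan‑Lam coupling of F7 with 8 (Cu(OAc)2, pyridine, 4 Å molecular sieves, CH2Cl2, air, rt) would then give 9 under nearly neutral conditions.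

Step 7. Electron transfer to the electron‑rich chroman may be slow, so the benzyl ether may cleave incompletely at low temperature, or the aryl ether may be cleaved reductively on warming. The fallback sets out from 12 and returns at 14. Radical chain desulfurisation (Bu3SnH, AIBN, toluene, 100 °C) would give (2R)‑6‑(benzyloxy)‑2,7,8‑trimethyl‑2‑(C41 chain)chromane F8. SN2 debenzylation of F8 with NaSEt in DMF at 110 °C would then give 14.

**Further compounds**

F1 | step 6 | (R)‑2‑methyl‑2‑(C41 chain)oxirane | CC(C)=CCC/C(C)=C/CC/C(C)=C/CC/C(C)=C/CC/C(C)=C/CC/C(C)=C/CC/C(C)=C/CC/C(C)=C/CC[C@]1(C)CO1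
F2 | step 6 | 1‑(chloromethyl)‑2,5‑dimethoxy‑3,4‑dimethylbenzene | ClCc1cc(OC)c(C)c(C)c1OC
F3 | step 6 | (2,5‑dimethoxy‑3,4‑dimethylbenzyl)magnesium chloride | Cl[Mg]Cc1cc(OC)c(C)c(C)c1OC
F4 | step 6 | (R)‑4‑(2,5‑dimethoxy‑3,4‑dimethylphenyl)‑2‑(C41 chain)butan‑2‑ol | CC(C)=CCC/C(C)=C/CC/C(C)=C/CC/C(C)=C/CC/C(C)=C/CC/C(C)=C/CC/C(C)=C/CC/C(C)=C/CC[C@@](C)(O)CCc1cc(OC)c(C)c(C)c1OC
F5 | step 6 | (R)‑2‑[3‑hydroxy‑3‑(C41 chain)butyl]‑5,6‑dimethyl‑1,4‑benzoquinone | CC(C)=CCC/C(C)=C/CC/C(C)=C/CC/C(C)=C/CC/C(C)=C/CC/C(C)=C/CC/C(C)=C/CC/C(C)=C/CC[C@@](C)(O)CCC1=CC(=O)C(C)=C(C)C1=O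
F6 | step 6 | (2R)‑8a‑methoxy‑2,7,8‑trimethyl‑2‑(C41 chain)‑2,3,4,8a‑tetrahydro‑6H‑chromen‑6‑one | CC(C)=CCC/C(C)=C/CC/C(C)=C/CC/C(C)=C/CC/C(C)=C/CC/C(C)=C/CC/C(C)=C/CC/C(C)=C/CC[C@]1(C)CCC2=CC(=O)C(C)=C(C)C2(OC)O1
F7 | step 5 | alkenyl pinacol boronate of 4 | CC(C)=CCC/C(C)=C/CC/C(C)=C/CC/C(C)=C/CC/C(C)=C/CC/C(C)=C/CC/C(C)=C/CC/C(C)=C/CCC(=C)B1OC(C)(C)C(C)(C)O1
F8 | step 7 | (2R)‑6‑(benzyloxy)‑2,7,8‑trimethyl‑2‑(C41 chain)chromane | CC(C)=CCC/C(C)=C/CC/C(C)=C/CC/C(C)=C/CC/C(C)=C/CC/C(C)=C/CC/C(C)=C/CC/C(C)=C/CC[C@]1(C)CCc2cc(OCc3ccccc3)c(C)c(C)c2O1
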